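**Plan**

1. Numbering (target SMILES order): C1 CH–OAc, C2 CH2, C3 quaternary C–CH3, C4 CHOH, C5 CH2, C6 =C(CH3), C7 =CH, C8 CH–O-aroyl, C9 fusion CH, C10 C(OH)iPr. Ring A is C1, C2, C3, C9, C10 (five-membered); ring B is C3 to C9 (seven-membered).
2. Enabling feature: C9 lies between the oxygenated C8 and the isopropyl-bearing C10, and C1–C2 leads back to the quaternary C3. With C8 as a ketone, ring A is therefore a C2–C3–C9 cyclopropane that has taken a terminal alkyne (C1H≡C10–iPr) into its C2–C9 bond.
3. Retrosynthetic cuts, in order: both ester C–O bonds; the C1–O and C10–O bonds (back to a C1=C10 alkene) and the C6=C7 unsaturation (back to a C8 ketone); C1–C2 and C9–C10 together; the cyclopropane bonds C2–C3 and C2–C9; C3=C9; finally C3–C4 and C8–C9 at the two carbonyls of a 3-methylglutarate.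
4. Forward order: the acyclic C3–C9 chain is built on dimethyl 3-methylglutarate by two Weinreb ketone syntheses, ring B is closed by metathesis, the cyclopropane is added by methylene transfer, and ring A is closed by the SmI2-catalysed ketyl-radical annulation. Desaturation, dihydroxylation, acetylation, reduction, aroylation and desilylation follow.
5. Stereochemistry: C4 from a CBS reduction (absolute control); C3 from cyclopropanation anti to the C4 silyloxy group; C9 from the enforced cis ring fusion of the annulation; C1 and C10 from convex-face OsO4 addition; C8 from convex-face hydride delivery. The temporary C6 centre comes from an enzymatic desymmetrisation.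

Key step: step 10

Remark: the C6 methyl stereocentre carried from step 1 to compound 12 is erased in step 11. Incomplete selectivity in step 1 would therefore cost material as C6 epimers but would not lower the enantiopurity of 22, which rests on step 4. Atom numbers C1–C10 of the plan are used throughout.

**Route**

Step 1
Reactants: 1 dimethyl 3-methylpentanedioate (dimethyl 3-methylglutarate)
Product: 2 (3R)-5-methoxy-3-methyl-5-oxopentanoic acid (R half-ester)
Conditions: pig liver esterase, phosphate buffer (pH 7)/MeOH 4:1, −10 °C, pH-stat with 1 M NaOH; then HCl to pH 2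
Reagents that add atoms: water, O
Why: Enzymatic desymmetrisation, in which the esterase hydrolyses one enantiotopic ester group of the prochiral diester, is a known reaction of 3-substituted glutarates and should give the R half-ester, fixing the temporary C6 centre.

Step 2
Reactants: 2 (3R)-5-methoxy-3-methyl-5-oxopentanoic acid
Product: 3 methyl (3R)-5-[methoxy(methyl)amino]-3-methyl-5-oxopentanoate
Conditions: MeNHOMe·HCl, EDC·HCl, N-methylmorpholine, CH2Cl2, 0 °C to rt
Reagents that add atoms: N,O-dimethylhydroxylamine hydrochloride, CNOC.Cl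
Why: Carbodiimide amide coupling converts the free acid into the Weinreb amide and leaves the methyl ester untouched.

Step 3
Reactants: 3 methyl (3R)-5-[methoxy(methyl)amino]-3-methyl-5-oxopentanoate
Product: 4 methyl (3R)-3,6-dimethyl-5-oxohept-6-enoate
Conditions: CH2=C(CH3)MgBr (1.2 equiv), THF, −20 to 0 °C; cold 1 M HCl
Reagents that add atoms: isopropenylmagnesium bromide, CC(=C)[Mg]Br
Why: In this Weinreb ketone synthesis the chelated tetrahedral adduct stops at mono-addition, the amide reacts ahead of the methyl ester at low temperature, and the acidic quench keeps the released amine from adding to the new enone (this forms the C3–C4 bond).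

Step 4
Reactants: 4 methyl (3R)-3,6-dimethyl-5-oxohept-6-enoate
Product: 5 methyl (3R,5S)-5-hydroxy-3,6-dimethylhept-6-enoate
Conditions: (R)-2-methyl-CBS-oxazaborolidine (20 mol %), catecholborane, toluene, −78 °C; MeOH, then aq. NaOH wash
Reagents that add atoms: none
Why: In this Corey–Bakshi–Shibata reduction the isopropenyl group acts as the large and the CH2 chain as the small substituent, so the (R)-catalyst should deliver hydride to give the 5S allylic alcohol (C4 of the target), the centre that fixes the absolute configuration of the series, while catecholborane spares the ester and the alkene.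

Step 5
Reactants: 5 methyl (3R,5S)-5-hydroxy-3,6-dimethylhept-6-enoate
Product: 6 methyl (3R,5S)-5-[(tert-butyldimethylsilyl)oxy]-3,6-dimethylhept-6-enoate
Conditions: TBSOTf, 2,6-lutidine, CH2Cl2, −78 °C
Reagents that add atoms: tert-butyldimethylsilyl trifluoromethanesulfonate, CC(C)(C)[Si](C)(C)OS(=O)(=O)C(F)(F)F
Why: Standard silylation of a secondary allylic alcohol, run cold and directly after step 4 so that the δ-hydroxy ester has no opportunity to lactonise.

Step 6
Reactants: 6 methyl (3R,5S)-5-[(tert-butyldimethylsilyl)oxy]-3,6-dimethylhept-6-enoate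
Product: 7 (3R,5S)-5-[(tert-butyldimethylsilyl)oxy]-N-methoxy-N,3,6-trimethylhept-6-enamide
Conditions: MeNHOMe·HCl, iPrMgCl, THF, −20 to 0 °C
Reagents that add atoms: N,O-dimethylhydroxylamine hydrochloride, CNOC.Cl
Why: Direct ester-to-Weinreb-amide exchange with the chloromagnesium amide generated in the flask is a standard aminolysis that tolerates silyl ethers and alkenes.

Step 7
Reactants: 7 (3R,5S)-5-[(tert-butyldimethylsilyl)oxy]-N-methoxy-N,3,6-trimethylhept-6-enamide
Product: 8 (5R,7S)-7-[(tert-butyldimethylsilyl)oxy]-5,8-dimethylnona-1,8-dien-3-one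
Conditions: CH2=CHMgBr, THF, −20 to 0 °C; cold 1 M HCl
Reagents that add atoms: vinylmagnesium bromide, C=C[Mg]Br
Why: Weinreb ketone synthesis gives the vinyl ketone (C8–C9 bond) without over-addition, and the cold acidic quench avoids conjugate addition of the released amine.

Step 8
Reactants: 8 (5R,7S)-7-[(tert-butyldimethylsilyl)oxy]-5,8-dimethylnona-1,8-dien-3-one
Product: 9 (4S,6R)-4-[(tert-butyldimethylsilyl)oxy]-3,6-dimethylcyclohept-2-en-1-one (silyloxy group and C6 methyl cis)
Conditions: second-generation Hoveyda–Grubbs catalyst [RuCl2(H2IMes)(=CH–C6H4-2-OiPr)] (5–10 mol %), toluene (0.005 M), 80 °C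
Reagents that add atoms: none
Why: Ring-closing metathesis of a vinyl ketone with a 1,1-disubstituted alkene to a trisubstituted cycloheptenone is a known use of second-generation ruthenium carbenes and is driven by loss of ethene under dilute, hot conditions (this closes ring B at C3=C9).

Step 9
Reactants: 9 (4S,6R)-4-[(tert-butyldimethylsilyl)oxy]-3,6-dimethylcyclohept-2-en-1-one
Product: 10 (1R,4R,6S,7S)-6-[(tert-butyldimethylsilyl)oxy]-4,7-dimethylbicyclo[5.1.0]octan-2-one (cyclopropane CH2 trans to the silyloxy group)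
Conditions: Me3S(O)I, NaH, DMSO, rt; then 9, rt to 50 °C
Reagents that add atoms: trimethylsulfoxonium iodide, C[S+](C)(C)=O.[I-]
Why: In this Corey–Chaykovsky cyclopropanation dimethylsulfoxonium methylide adds in conjugate fashion to the β-methyl enone and the enolate closes with loss of DMSO; the ylide should approach C3 from the ring face opposite the adjacent silyloxy group and the C6 methyl, which sets the quaternary C3.

Step 10
Reactants: 10 (1R,4R,6S,7S)-6-[(tert-butyldimethylsilyl)oxy]-4,7-dimethylbicyclo[5.1.0]octan-2-one; 11 3-methylbut-1-yne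
Product: 12 (3aR,6R,8S,8aS)-8-[(tert-butyldimethylsilyl)oxy]-6,8a-dimethyl-3-(propan-2-yl)-3a,5,6,7,8,8a-hexahydroazulen-4(1H)-one (cis-fused; C1=C10 alkene, C8 ketone)
Conditions: SmI2 (25 mol %), Sm metal (25 mol %), 11 (10 equiv), THF, 55 °C, sealed tube
Reagents that add atoms: none
Why: Divalent samarium reduces the C8 ketone of 10 to its ketyl, the exocyclic cyclopropane bond C2–C9 opens to a trivalent samarium enolate (C8=C9) and a primary C2 radical, this radical adds to the CH terminus of 11 (C1–C2) and the resulting C10 vinyl radical attacks the enolate carbon C9 (C9–C10), after which the new ketyl hands its electron back to trivalent samarium so that SmI2 turns over, the Sm metal returning stray trivalent samarium to the divalent state. The closest known reaction is the SmI2-catalysed formal [3+2] cycloaddition (radical relay) of alkyl cyclopropyl ketones, fused bicyclic ones included, with terminal alkynes. Ring A is closed by a 5-exo-trig attack of the vinyl radical on the C8=C9 enolate double bond. The one new stereocentre, C9, is set cis to the C3 methyl because the C2–C1=C10 chain hangs from C3 on the face the cyclopropane occupied and can only reach that face of C9. The step needs cleavage of C2–C9 instead of C3–C9 and attack at the alkyne CH instead of the isopropyl-bearing carbon; the first is secured by the better overlap of the exocyclic bond with the ketyl in the fused bicyclo[5.1.0] frame, the second by the steric bias of a terminal alkyne toward the more substituted vinyl radical. Because an alkylacetylene is a slower radical acceptor than an arylacetylene, 11 is used in large excess in a closed vessel.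

Step 11
Reactants: 12 (3aR,6R,8S,8aS)-8-[(tert-butyldimethylsilyl)oxy]-6,8a-dimethyl-3-(propan-2-yl)-3a,5,6,7,8,8a-hexahydroazulen-4(1H)-one
Product: 14 (3aR,8S,8aS)-8-[(tert-butyldimethylsilyl)oxy]-6,8a-dimethyl-3-(propan-2-yl)-3a,7,8,8a-tetrahydroazulen-4(1H)-one, via trimethylsilyl enol ether 13 (not isolated)
Conditions: LiN(iPr)2 (LDA), THF, −78 °C; TMSCl, −78 to 0 °C; then Pd(OAc)2 (1.1 equiv), MeCN, rt
Reagents that add atoms: none
Why: In this Saegusa–Ito oxidation kinetic deprotonation should occur at the unhindered C7 methylene and not at the tertiary, doubly flanked C9–H, and the divalent palladium enolate formed from silyl enol ether 13 undergoes β-hydride elimination to the C6=C7 enone, which also removes the C6 stereocentre.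

Step 12
Reactants: 14 (3aR,8S,8aS)-8-[(tert-butyldimethylsilyl)oxy]-6,8a-dimethyl-3-(propan-2-yl)-3a,7,8,8a-tetrahydroazulen-4(1H)-one
Product: 15 (2S,3R,3aS,8S,8aS)-8-[(tert-butyldimethylsilyl)oxy]-2,3-dihydroxy-6,8a-dimethyl-3-(propan-2-yl)-2,3,3a,7,8,8a-hexahydroazulen-4(1H)-one
Conditions: OsO4 (5 mol %), NMO, acetone/H2O 8:1, rt
Reagents that add atoms: osmium tetroxide, O=[Os](=O)(=O)=O; N-methylmorpholine N-oxide, C[N+]1([O-])CCOCC1; water, O
Why: In this Upjohn dihydroxylation OsO4 should react with the electron-rich trisubstituted C1=C10 alkene in preference to the electron-poor enone and add from the convex face of the cis-fused bicycle (the face of the C9 hydrogen and C3 methyl, away from ring B), setting C1 and C10.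

Step 13
Reactants: 15 (2S,3R,3aS,8S,8aS)-8-[(tert-butyldimethylsilyl)oxy]-2,3-dihydroxy-6,8a-dimethyl-3-(propan-2-yl)-2,3,3a,7,8,8a-hexahydroazulen-4(1H)-one
Product: 16 (2S,3R,3aS,8S,8aS)-8-[(tert-butyldimethylsilyl)oxy]-3-hydroxy-6,8a-dimethyl-4-oxo-3-(propan-2-yl)-1,2,3,3a,4,7,8,8a-octahydroazulen-2-yl acetate
Conditions: Ac2O, pyridine, DMAP (10 mol %), CH2Cl2, 0 °C to rt
Reagents that add atoms: acetic anhydride, CC(=O)OC(C)=O
Why: DMAP-catalysed acetylation is selective for the secondary C1 hydroxyl because the tertiary C10 hydroxyl does not acylate under these mild conditions.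

Step 14
Reactants: 16 (2S,3R,3aS,8S,8aS)-8-[(tert-butyldimethylsilyl)oxy]-3-hydroxy-6,8a-dimethyl-4-oxo-3-(propan-2-yl)-1,2,3,3a,4,7,8,8a-octahydroazulen-2-yl acetate
Product: 17 (2S,3R,3aR,4S,8S,8aS)-8-[(tert-butyldimethylsilyl)oxy]-3,4-dihydroxy-6,8a-dimethyl-3-(propan-2-yl)-1,2,3,3a,4,7,8,8a-octahydroazulen-2-yl acetate
Conditions: NaBH4, CeCl3·7H2O, MeOH, −78 °C
Reagents that add atoms: none
Why: Luche reduction gives clean 1,2-reduction of the enone, and hydride should enter at C8 from the convex face, away from the C9–C10 bond and the concave-side isopropyl group, placing the new hydroxyl trans to the C9 hydrogen as in the target.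

Step 15
Reactants: 18 4-hydroxybenzoic acid
Product: 20 4-[(tert-butyldimethylsilyl)oxy]benzoic acid, via bis-silylated benzoate 19 (not isolated)
Conditions: TBSCl (2.5 equiv), imidazole, DMF, rt; then AcOH/THF/H2O 3:1:1, rt
Reagents that add atoms: tert-butyldimethylsilyl chloride, CC(C)(C)[Si](C)(C)Cl
Why: Silylation of both acidic hydroxyls followed by selective hydrolysis of the labile silyl ester is the standard route to the O-silylated phenolic acid.

Step 16
Reactants: 17 (2S,3R,3aR,4S,8S,8aS)-8-[(tert-butyldimethylsilyl)oxy]-3,4-dihydroxy-6,8a-dimethyl-3-(propan-2-yl)-1,2,3,3a,4,7,8,8a-octahydroazulen-2-yl acetate; 20 4-[(tert-butyldimethylsilyl)oxy]benzoic acid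
Product: 21 (2S,3R,3aR,4S,8S,8aS)-2-(acetyloxy)-8-[(tert-butyldimethylsilyl)oxy]-3-hydroxy-6,8a-dimethyl-3-(propan-2-yl)-1,2,3,3a,4,7,8,8a-octahydroazulen-4-yl 4-[(tert-butyldimethylsilyl)oxy]benzoate
Conditions: DCC, DMAP, CH2Cl2, 0 °C to rt
Reagents that add atoms: none
Why: Steglich esterification acylates the secondary allylic C8 hydroxyl with retention, while the tertiary C10 hydroxyl stays free.

Step 17
Reactants: 21 (2S,3R,3aR,4S,8S,8aS)-2-(acetyloxy)-8-[(tert-butyldimethylsilyl)oxy]-3-hydroxy-6,8a-dimethyl-3-(propan-2-yl)-1,2,3,3a,4,7,8,8a-octahydroazulen-4-yl 4-[(tert-butyldimethylsilyl)oxy]benzoate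
Product: 22 (2S,3R,3aR,4S,8S,8aS)-2-(acetyloxy)-3,8-dihydroxy-6,8a-dimethyl-3-(propan-2-yl)-1,2,3,3a,4,7,8,8a-octahydroazulen-4-yl 4-hydroxybenzoate (CNP0146780.2)
Conditions: HF·pyridine, pyridine, THF, 0 °C to rt
Reagents that add atoms: none
Why: Fluoride cleaves the aryl and the secondary silyl ether under buffered, weakly acidic conditions that should leave the acetate, the allylic aroyl ester and the tertiary alcohol intact.

**Compound list**

1 | dimethyl 3-methylpentanedioate | COC(=O)CC(C)CC(=O)OC | starting material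
2 | (3R)-5-methoxy-3-methyl-5-oxopentanoic acid | OC(=O)C[C@@H](C)CC(=O)OC | intermediate
3 | methyl (3R)-5-[methoxy(methyl)amino]-3-methyl-5-oxopentanoate | CON(C)C(=O)C[C@@H](C)CC(=O)OC | intermediate
4 | methyl (3R)-3,6-dimethyl-5-oxohept-6-enoate | C=C(C)C(=O)C[C@@H](C)CC(=O)OC | intermediate
5 | methyl (3R,5S)-5-hydroxy-3,6-dimethylhept-6-enoate | C=C(C)[C@@H](O)C[C@@H](C)CC(=O)OC | intermediate
6 | methyl (3R,5S)-5-[(tert-butyldimethylsilyl)oxy]-3,6-dimethylhept-6-enoate | C=C(C)[C@@H](O[Si](C)(C)C(C)(C)C)C[C@@H](C)CC(=O)OC | intermediate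
7 | (3R,5S)-5-[(tert-butyldimethylsilyl)oxy]-N-methoxy-N,3,6-trimethylhept-6-enamide | C=C(C)[C@@H](O[Si](C)(C)C(C)(C)C)C[C@@H](C)CC(=O)N(C)OC | intermediate
8 | (5R,7S)-7-[(tert-butyldimethylsilyl)oxy]-5,8-dimethylnona-1,8-dien-3-one | C=C(C)[C@@H](O[Si](C)(C)C(C)(C)C)C[C@@H](C)CC(=O)C=C | intermediate
9 | (4S,6R)-4-[(tert-butyldimethylsilyl)oxy]-3,6-dimethylcyclohept-2-en-1-one | O=C1C=C(C)[C@@H](O[Si](C)(C)C(C)(C)C)C[C@@H](C)C1 | intermediate
10 | (1R,4R,6S,7S)-6-[(tert-butyldimethylsilyl)oxy]-4,7-dimethylbicyclo[5.1.0]octan-2-one | C1[C@]2(C)[C@@H](O[Si](C)(C)C(C)(C)C)C[C@@H](C)CC(=O)[C@H]12 | intermediate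
11 | 3-methylbut-1-yne | CC(C)C#C | starting material
12 | (3aR,6R,8S,8aS)-8-[(tert-butyldimethylsilyl)oxy]-6,8a-dimethyl-3-(propan-2-yl)-3a,5,6,7,8,8a-hexahydroazulen-4(1H)-one | C=1C[C@]2(C)[C@@H](O[Si](C)(C)C(C)(C)C)C[C@@H](C)CC(=O)[C@@H]2C=1C(C)C | intermediate
13 | trimethylsilyl enol ether of 12 (Me3SiO on C8, C7=C8 double bond) | C=1C[C@]2(C)[C@@H](O[Si](C)(C)C(C)(C)C)C[C@@H](C)C=C(O[Si](C)(C)C)[C@@H]2C=1C(C)C | intermediate
14 | (3aR,8S,8aS)-8-[(tert-butyldimethylsilyl)oxy]-6,8a-dimethyl-3-(propan-2-yl)-3a,7,8,8a-tetrahydroazulen-4(1H)-one | C=1C[C@]2(C)[C@@H](O[Si](C)(C)C(C)(C)C)CC(C)=CC(=O)[C@@H]2C=1C(C)C | intermediate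
15 | (2S,3R,3aS,8S,8aS)-8-[(tert-butyldimethylsilyl)oxy]-2,3-dihydroxy-6,8a-dimethyl-3-(propan-2-yl)-2,3,3a,7,8,8a-hexahydroazulen-4(1H)-one | O[C@H]1C[C@]2(C)[C@@H](O[Si](C)(C)C(C)(C)C)CC(C)=CC(=O)[C@@H]2[C@]1(O)C(C)C | intermediate
16 | (2S,3R,3aS,8S,8aS)-8-[(tert-butyldimethylsilyl)oxy]-3-hydroxy-6,8a-dimethyl-4-oxo-3-(propan-2-yl)-1,2,3,3a,4,7,8,8a-octahydroazulen-2-yl acetate | CC(=O)O[C@H]1C[C@]2(C)[C@@H](O[Si](C)(C)C(C)(C)C)CC(C)=CC(=O)[C@@H]2[C@]1(O)C(C)C | intermediate
17 | (2S,3R,3aR,4S,8S,8aS)-8-[(tert-butyldimethylsilyl)oxy]-3,4-dihydroxy-6,8a-dimethyl-3-(propan-2-yl)-1,2,3,3a,4,7,8,8a-octahydroazulen-2-yl acetate | CC(=O)O[C@H]1C[C@]2(C)[C@@H](O[Si](C)(C)C(C)(C)C)CC(C)=C[C@H](O)[C@@H]2[C@]1(O)C(C)C | intermediate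
18 | 4-hydroxybenzoic acid | OC(=O)c1ccc(O)cc1 | starting material
19 | tert-butyldimethylsilyl 4-[(tert-butyldimethylsilyl)oxy]benzoate | CC(C)(C)[Si](C)(C)OC(=O)c1ccc(O[Si](C)(C)C(C)(C)C)cc1 | intermediate
20 | 4-[(tert-butyldimethylsilyl)oxy]benzoic acid | OC(=O)c1ccc(O[Si](C)(C)C(C)(C)C)cc1 | intermediate
21 | (2S,3R,3aR,4S,8S,8aS)-2-(acetyloxy)-8-[(tert-butyldimethylsilyl)oxy]-3-hydroxy-6,8a-dimethyl-3-(propan-2-yl)-1,2,3,3a,4,7,8,8a-octahydroazulen-4-yl 4-[(tert-butyldimethylsilyl)oxy]benzoate | CC(=O)O[C@H]1C[C@]2(C)[C@@H](O[Si](C)(C)C(C)(C)C)CC(C)=C[C@H](OC(=O)c3ccc(O[Si](C)(C)C(C)(C)C)cc3)[C@@H]2[C@]1(O)C(C)C | intermediate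
22 | (2S,3R,3aR,4S,8S,8aS)-2-(acetyloxy)-3,8-dihydroxy-6,8a-dimethyl-3-(propan-2-yl)-1,2,3,3a,4,7,8,8a-octahydroazulen-4-yl 4-hydroxybenzoate | CC(=O)O[C@H]1C[C@]2(C)[C@@H](O)CC(C)=C[C@H](OC(=O)c3ccc(O)cc3)[C@@H]2[C@]1(O)C(C)C | target

**Step count**

Total: 17 steps. Longest linear sequence: 16 steps (steps 1–14, 16, 17); step 15 is the one-step side branch.

**Steps most likely to fail**

1. Step 10. Addition of the neopentyl-type C2 radical to an unactivated alkylacetylene may be too slow. Hydrogen-atom transfer (from THF, or across the ring from C6–H or C7–H) could then drain the radical and leave the samarium trapped as the trivalent enolate. Fragmentation of the endocyclic C3–C9 bond is a second possible leak. The fallback builds ring A by a polar annulation and sets out from enone 9. The allene 4-methyl-3-(trimethylsilyl)penta-1,2-diene F1 would be prepared from commercial 3-bromo-1-(trimethylsilyl)prop-1-yne and iPrMgCl with CuBr·LiBr in THF by SN2′ substitution. It would be combined with 9 and TiCl4 in CH2Cl2 at −78 °C (Danheiser annulation: attack of the allene CH2 on C3 anti to the silyloxy group, 1,2-silyl shift, closure of the titanium enolate at C9) to give the C1-silyl cyclopentene F2. Protodesilylation (CF3CO2H, CH2Cl2, 0 °C) would then come back to the route at 12.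

2. Step 9. Conjugate addition of the ylide to a β,β-disubstituted enone next to a silyloxy-bearing carbon may be slow, so that deprotonation of the enone and poor facial discrimination intervene. The fallback forms ring B and the cyclopropane together by intramolecular carbenoid addition and sets out from ester 6. Saponification (LiOH, THF/H2O) would give (3R,5S)-5-[(tert-butyldimethylsilyl)oxy]-3,6-dimethylhept-6-enoic acid F3. Treatment with iBuOCOCl and N-methylmorpholine would give the isobutyl carbonic mixed anhydride F4, and CH2N2 in Et2O would convert this into (4R,6S)-6-[(tert-butyldimethylsilyl)oxy]-1-diazo-4,7-dimethyloct-7-en-2-one F5. Slow addition of F5 to Cu(acac)2 in toluene at 80 °C should add the copper carbenoid carbon (the future C9) across the isopropenyl group and come back to the route at 10. If both alkene faces react, the isomer with the CH2 anti to the silyloxy group would be separated.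

3. Step 14. Hydride may be delivered from the concave face, which would invert C8. The fallback sets out from 16: if its reduction gives mainly the C8-epimeric allylic alcohol F6, this would be esterified with inversion in a Mitsunobu reaction with acid 20 (PPh3, DIAD, toluene, 0 °C to rt). That comes back to the route at 21 and replaces step 16.

**Further compounds**

F1 | step 10 | 4-methyl-3-(trimethylsilyl)penta-1,2-diene | C=C=C([Si](C)(C)C)C(C)C
F2 | step 10 | C1-silyl cyclopentene: (3aS,6R,8S,8aS)-8-[(tert-butyldimethylsilyl)oxy]-6,8a-dimethyl-3-(propan-2-yl)-2-(trimethylsilyl)-3a,5,6,7,8,8a-hexahydroazulen-4(1H)-one | C[Si](C)(C)C=1C[C@]2(C)[C@@H](O[Si](C)(C)C(C)(C)C)C[C@@H](C)CC(=O)[C@@H]2C=1C(C)C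
F3 | step 9 | (3R,5S)-5-[(tert-butyldimethylsilyl)oxy]-3,6-dimethylhept-6-enoic acid | C=C(C)[C@@H](O[Si](C)(C)C(C)(C)C)C[C@@H](C)CC(=O)O
F4 | step 9 | isobutyl carbonic mixed anhydride of F3 | C=C(C)[C@@H](O[Si](C)(C)C(C)(C)C)C[C@@H](C)CC(=O)OC(=O)OCC(C)C
F5 | step 9 | (4R,6S)-6-[(tert-butyldimethylsilyl)oxy]-1-diazo-4,7-dimethyloct-7-en-2-one | C=C(C)[C@@H](O[Si](C)(C)C(C)(C)C)C[C@@H](C)CC(=O)C=[N+]=[N-]
F6 | step 14 | C8-epimeric allylic alcohol (C8 epimer of 17) | CC(=O)O[C@H]1C[C@]2(C)[C@@H](O[Si](C)(C)C(C)(C)C)CC(C)=C[C@@H](O)[C@@H]2[C@]1(O)C(C)C
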